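The route rests on cutting the cyclohexene into three pieces: C2–C3 from an α-silyloxy aldehyde, C4–C5 from a nitroalkene and C6–C1–C7 from a 2-phosphonoacrylate. One pot forms C3–C4 (enamine Michael), C5–C6 (nitronate Michael) and C1=C2 (intramolecular HWE), closing the six-membered ring with the cis C3–O/C4–i-Pr pair set and C7 at ester level. The precursors are TBSO-acetaldehyde, (E)-3-methyl-1-nitrobut-1-ene and ethyl 2-(diethoxyphosphoryl)acrylate. The feature exploited is the ring array C1(C7)=C2–C3(O)–C4(i-Pr)–C5–C6. The C5 nitro group is then excised by reduction and Cope elimination, the C5=C6 alkene is dihydroxylated anti to the isopropyl group, and the four oxygens are differentiated.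

Key step: step 4

Remark on numbering: locants and descriptors use the ring numbering C1 (bears C7), C2 (olefinic CH), C3 (O), C4 (i-Pr), C5, C6 throughout, not lowest-locant rules.

Remark on the nitro group: base alone is not relied on to expel HNO2 from 13, because the C6 hydrogens are only allylic (cross-conjugated to the ester) and base would simply store the compound as its C5 nitronate. The C5=C6 alkene is therefore made through the amine and its N-oxide.

Remark on the catalyst: the antipode of the amine–thiourea catalyst that delivers the (2R,3R) aldehyde 11 is assumed; both antipodes are available.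

Step 1
Reactants: 1 isobutyraldehyde; 2 nitromethane
Product: 3 3-methyl-1-nitrobutan-2-ol (racemic)
Conditions: MeNO2 (5 equiv), KOt-Bu (10 mol%), THF/t-BuOH, 0 °C → rt
Reagents that add atoms: none
Why: Henry (nitroaldol) addition of the nitronate to an unhindered aldehyde; the carbinol centre is racemic and is destroyed in step 2.

Step 2
Reactants: 3 3-methyl-1-nitrobutan-2-ol
Product: 5 (E)-3-methyl-1-nitrobut-1-ene, via mesylate 4 (not isolated)
Conditions: MsCl, Et3N, CH2Cl2, 0 °C
Reagents that add atoms: none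
Why: O-mesylation followed by E1cB elimination through the acidic CH2NO2 protons should give the conjugated nitroalkene as the more stable E isomer.

Step 3
Reactants: 6 triethyl phosphonoacetate; 7 paraformaldehyde
Product: 9 ethyl 2-(diethoxyphosphoryl)acrylate, via hydroxymethyl phosphonate 8 (not isolated)
Conditions: (CH2O)n, piperidine (cat.), MeOH, reflux; then TsOH (cat.), toluene, reflux (Dean–Stark)
Reagents that add atoms: none
Why: Knoevenagel-type hydroxymethylation of the doubly activated methylene followed by acid-catalysed dehydration is the standard preparation of this acrylate.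

Step 4
Reactants: 10 (tert-butyldimethylsilyloxy)acetaldehyde; 5 (E)-3-methyl-1-nitrobut-1-ene; 9 ethyl 2-(diethoxyphosphoryl)acrylate
Product: 13 ethyl (3S,4R,5S)-3-[(tert-butyldimethylsilyl)oxy]-4-isopropyl-5-nitrocyclohex-1-ene-1-carboxylate, via anti γ-nitroaldehyde 11 (not isolated), via acyclic nitro phosphonate 12 (not isolated)
Conditions: 10 (1.5 equiv), 5, 1-(2-aminocyclohexyl)-3-[3,5-bis(trifluoromethyl)phenyl]thiourea (15 mol%), CH2Cl2, rt; then 9, Cs2CO3, 0 °C; then EtOH, rt
Reagents that add atoms: none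
Why: The primary amine condenses with 10 to a Z-enamine held by an N–H···O(silyl) hydrogen bond, and this adds to the thiourea-bound nitroalkene 5 (enamine Michael addition) to form C3–C4 in 11. Cs2CO3 then turns the CH2NO2 group into its nitronate, which adds to 9 to form C5–C6 (12), and the phosphonate carbanion so generated attacks the aldehyde and expels diethyl phosphate (intramolecular Horner–Wadsworth–Emmons) to form C1=C2. The closest known reaction types are the anti-selective primary-amine/thiourea Michael addition of silyloxyacetaldehyde to nitroalkenes and the one-pot nitroaldehyde/vinylphosphonate Michael–HWE annulation. The ring closes by 6-exo-trig attack of the C1 carbanion on the C2 carbonyl. C3 and C4 are set by the catalyst (enamine geometry gives the anti adduct, which is 3,4-cis in the ring, and the chiral scaffold gives the absolute sense), while C5 equilibrates through the nitronate towards the trans isomer and is erased in step 7, so either C5 epimer can be carried on. The step needs anti diastereoselectivity, which the α-silyloxy group secures through the hydrogen-bonded enamine, and nitronate C-alkylation ahead of aldehyde epimerisation, which the acidity of the nitro α-protons and the fast intramolecular olefination secure.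

Step 5
Reactants: 13 ethyl (3S,4R,5S)-3-[(tert-butyldimethylsilyl)oxy]-4-isopropyl-5-nitrocyclohex-1-ene-1-carboxylate
Product: 14 ethyl (3S,4R,5S)-5-amino-3-[(tert-butyldimethylsilyl)oxy]-4-isopropylcyclohex-1-ene-1-carboxylate
Conditions: Zn dust, AcOH, EtOH, rt; aq. NaHCO3 work-up
Reagents that add atoms: none
Why: Dissolving-metal reduction of an aliphatic nitro group to the primary amine proceeds with retention at C5 and should leave the enoate and the silyl ether untouched.

Step 6
Reactants: 14 ethyl (3S,4R,5S)-5-amino-3-[(tert-butyldimethylsilyl)oxy]-4-isopropylcyclohex-1-ene-1-carboxylate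
Product: 15 ethyl (3S,4R,5S)-3-[(tert-butyldimethylsilyl)oxy]-5-(dimethylamino)-4-isopropylcyclohex-1-ene-1-carboxylate
Conditions: aq. HCHO (37%), NaBH(OAc)3, MeCN, rt
Reagents that add atoms: formaldehyde, C=O
Why: Twofold reductive amination with a mild hydride donor should give the tertiary amine without touching the conjugated ester.

Step 7
Reactants: 15 ethyl (3S,4R,5S)-3-[(tert-butyldimethylsilyl)oxy]-5-(dimethylamino)-4-isopropylcyclohex-1-ene-1-carboxylate
Product: 17 ethyl (3R,4R)-3-[(tert-butyldimethylsilyl)oxy]-4-isopropylcyclohexa-1,5-diene-1-carboxylate, via amine N-oxide 16 (not isolated)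
Conditions: m-CPBA (1.05 equiv), CH2Cl2, 0 °C; basic alumina filtration; THF/DMSO, 50–70 °C
Reagents that add atoms: none
Why: N-oxidation followed by Cope elimination (thermal syn Ei) should remove the allylic, more acidic syn hydrogen at C6 in preference to the hindered C4–H, giving the conjugated diene and erasing C5.

Step 8
Reactants: 17 ethyl (3R,4R)-3-[(tert-butyldimethylsilyl)oxy]-4-isopropylcyclohexa-1,5-diene-1-carboxylate
Product: 18 ethyl (3S,4R,5R,6S)-3-[(tert-butyldimethylsilyl)oxy]-5,6-dihydroxy-4-isopropylcyclohex-1-ene-1-carboxylate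
Conditions: OsO4 (2 mol%), NMO, acetone/H2O, 0 °C → rt
Reagents that add atoms: osmium tetroxide (catalytic carrier), O=[Os](=O)(=O)=O; N-methylmorpholine N-oxide, C[N+]1([O-])CCOCC1; water, O
Why: Upjohn dihydroxylation should select the disubstituted C5=C6 bond over the electron-poor, trisubstituted C1=C2 enoate and add both oxygens syn from the face opposite the C4 isopropyl (and C3 silyloxy) group, setting C5 and C6.

Step 9
Reactants: 18 ethyl (3S,4R,5R,6S)-3-[(tert-butyldimethylsilyl)oxy]-5,6-dihydroxy-4-isopropylcyclohex-1-ene-1-carboxylate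
Product: 19 (3S,4R,5R,6S)-3-[(tert-butyldimethylsilyl)oxy]-1-(hydroxymethyl)-4-isopropylcyclohex-1-ene-5,6-diol
Conditions: DIBAL-H (5 equiv), CH2Cl2, −78 → 0 °C; Rochelle salt
Reagents that add atoms: none
Why: DIBAL-H reduces the enoate by 1,2-addition to the primary allylic alcohol, with the excess hydride covering the two free hydroxyls.

Step 10
Reactants: 19 (3S,4R,5R,6S)-3-[(tert-butyldimethylsilyl)oxy]-1-(hydroxymethyl)-4-isopropylcyclohex-1-ene-5,6-diol
Product: 20 6,7-O-(di-tert-butylsilylene) derivative of 19 (six-membered ring Si–O7–C7–C1–C6–O6; C5–OH free; 3S,4R,5R,6S)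
Conditions: t-Bu2Si(OTf)2 (1.05 equiv), 2,6-lutidine, CH2Cl2, −20 → 0 °C
Reagents that add atoms: di-tert-butylsilyl bis(trifluoromethanesulfonate), CC(C)(C)[Si](OS(=O)(=O)C(F)(F)F)(OS(=O)(=O)C(F)(F)F)C(C)(C)C
Why: Silylene protection of a 1,3-diol: the primary O7 is silylated first and the ring can then close only onto O6 (six-membered; O5 would need seven), which singles out C5–OH.

Step 11
Reactants: 20 6,7-O-(di-tert-butylsilylene) derivative of 19
Product: 21 5-O-acetyl derivative of 20 (3S,4R,5R,6S)
Conditions: Ac2O, pyridine, DMAP (cat.), CH2Cl2, rt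
Reagents that add atoms: acetic anhydride, CC(=O)OC(C)=O
Why: DMAP-catalysed acetylation of the only free hydroxyl places the acetate on O5 with retention.

Step 12
Reactants: 21 5-O-acetyl derivative of 20
Product: 22 (3S,4S,5R,6S)-3,6-dihydroxy-1-(hydroxymethyl)-4-isopropylcyclohex-1-en-5-yl acetate
Conditions: HF·pyridine, pyridine, THF, 0 °C → rt
Reagents that add atoms: none
Why: Fluoride-mediated desilylation cleaves the silylene and the C3 silyl ether together, and the buffered acidic medium should spare the acetate and disfavour acyl migration.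

Step 13
Reactants: 22 (3S,4S,5R,6S)-3,6-dihydroxy-1-(hydroxymethyl)-4-isopropylcyclohex-1-en-5-yl acetate
Product: 23 (3S,4S,5R,6S)-1-{[(tert-butyldimethylsilyl)oxy]methyl}-3,6-dihydroxy-4-isopropylcyclohex-1-en-5-yl acetate
Conditions: TBSCl (1.05 equiv), imidazole, CH2Cl2, −20 → 0 °C
Reagents that add atoms: tert-butyldimethylsilyl chloride, CC(C)(C)[Si](C)(C)Cl
Why: Selective silylation of the primary allylic hydroxyl over the two hindered secondary ones.

Step 14
Reactants: 23 (3S,4S,5R,6S)-1-{[(tert-butyldimethylsilyl)oxy]methyl}-3,6-dihydroxy-4-isopropylcyclohex-1-en-5-yl acetate; 24 tigloyl chloride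
Product: 25 7-O-TBS ether of the target (3S,4S,5R,6S; O3 and O6 tigloylated; O5 acetylated)
Conditions: 24 (4 equiv), pyridine, DMAP, CH2Cl2, 0 °C → rt
Reagents that add atoms: none
Why: DMAP-catalysed acylation with the acid chloride esterifies both secondary allylic hydroxyls at oxygen, so C3 and C6 keep their configuration and the E geometry of the acyl group is retained.

Step 15
Reactants: 25 7-O-TBS ether of the target
Product: 26 target CNP0169590.1
Conditions: HF·pyridine, pyridine, THF, 0 °C
Reagents that add atoms: none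
Why: Fluoride cleavage of the primary silyl ether under buffered acidic conditions frees C7–OH without ester cleavage or acyl migration.

Compound list

1 | isobutyraldehyde | CC(C)C=O | starting material
2 | nitromethane | C[N+](=O)[O-] | starting material
3 | 3-methyl-1-nitrobutan-2-ol (racemic) | CC(C)C(O)C[N+](=O)[O-] | intermediate
4 | 3-methyl-1-nitrobutan-2-yl methanesulfonate (racemic, not isolated) | CC(C)C(OS(C)(=O)=O)C[N+](=O)[O-] | intermediate
5 | (E)-3-methyl-1-nitrobut-1-ene | CC(C)/C=C/[N+](=O)[O-] | intermediate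
6 | triethyl phosphonoacetate | CCOC(=O)CP(=O)(OCC)OCC | starting material
7 | paraformaldehyde (monomer shown) | C=O | starting material
8 | ethyl 2-(diethoxyphosphoryl)-3-hydroxypropanoate (not isolated) | CCOC(=O)C(CO)P(=O)(OCC)OCC | intermediate
9 | ethyl 2-(diethoxyphosphoryl)acrylate | C=C(C(=O)OCC)P(=O)(OCC)OCC | intermediate
10 | (tert-butyldimethylsilyloxy)acetaldehyde | O=CCO[Si](C)(C)C(C)(C)C | starting material
11 | (2R,3R)-2-[(tert-butyldimethylsilyl)oxy]-4-methyl-3-(nitromethyl)pentanal (anti, not isolated) | O=C[C@H](O[Si](C)(C)C(C)(C)C)[C@H](C(C)C)C[N+](=O)[O-] | intermediate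
12 | ethyl (5R,6R)-6-[(tert-butyldimethylsilyl)oxy]-2-(diethoxyphosphoryl)-5-isopropyl-4-nitro-7-oxoheptanoate (mixture at C2 and C4, not isolated) | O=C[C@H](O[Si](C)(C)C(C)(C)C)[C@H](C(C)C)C([N+](=O)[O-])CC(C(=O)OCC)P(=O)(OCC)OCC | intermediate
13 | ethyl (3S,4R,5S)-3-[(tert-butyldimethylsilyl)oxy]-4-isopropyl-5-nitrocyclohex-1-ene-1-carboxylate (3,4-cis; 4,5-trans) | CCOC(=O)C1=C[C@H](O[Si](C)(C)C(C)(C)C)[C@H](C(C)C)[C@@H]([N+](=O)[O-])C1 | intermediate
14 | ethyl (3S,4R,5S)-5-amino-3-[(tert-butyldimethylsilyl)oxy]-4-isopropylcyclohex-1-ene-1-carboxylate | CCOC(=O)C1=C[C@H](O[Si](C)(C)C(C)(C)C)[C@H](C(C)C)[C@@H](N)C1 | intermediate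
15 | ethyl (3S,4R,5S)-3-[(tert-butyldimethylsilyl)oxy]-5-(dimethylamino)-4-isopropylcyclohex-1-ene-1-carboxylate | CCOC(=O)C1=C[C@H](O[Si](C)(C)C(C)(C)C)[C@H](C(C)C)[C@@H](N(C)C)C1 | intermediate
16 | N-oxide of 15 (not isolated) | CCOC(=O)C1=C[C@H](O[Si](C)(C)C(C)(C)C)[C@H](C(C)C)[C@@H]([N+](C)(C)[O-])C1 | intermediate
17 | ethyl (3R,4R)-3-[(tert-butyldimethylsilyl)oxy]-4-isopropylcyclohexa-1,5-diene-1-carboxylate (3,4-cis) | CCOC(=O)C1=C[C@H](O[Si](C)(C)C(C)(C)C)[C@H](C(C)C)C=C1 | intermediate
18 | ethyl (3S,4R,5R,6S)-3-[(tert-butyldimethylsilyl)oxy]-5,6-dihydroxy-4-isopropylcyclohex-1-ene-1-carboxylate (cis-diol trans to i-Pr) | CCOC(=O)C1=C[C@H](O[Si](C)(C)C(C)(C)C)[C@H](C(C)C)[C@@H](O)[C@H]1O | intermediate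
19 | (3S,4R,5R,6S)-3-[(tert-butyldimethylsilyl)oxy]-1-(hydroxymethyl)-4-isopropylcyclohex-1-ene-5,6-diol | CC(C)(C)[Si](C)(C)O[C@H]1C=C(CO)[C@H](O)[C@H](O)[C@H]1C(C)C | intermediate
20 | 6,7-O-(di-tert-butylsilylene) derivative of 19, C5–OH free | CC(C)(C)[Si](C)(C)O[C@H]1C=C2CO[Si](C(C)(C)C)(C(C)(C)C)O[C@@H]2[C@H](O)[C@H]1C(C)C | intermediate
21 | 5-O-acetyl derivative of 20 | CC(C)(C)[Si](C)(C)O[C@H]1C=C2CO[Si](C(C)(C)C)(C(C)(C)C)O[C@@H]2[C@H](OC(C)=O)[C@H]1C(C)C | intermediate
22 | (3S,4S,5R,6S)-3,6-dihydroxy-1-(hydroxymethyl)-4-isopropylcyclohex-1-en-5-yl acetate | O[C@H]1C=C(CO)[C@H](O)[C@H](OC(C)=O)[C@H]1C(C)C | intermediate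
23 | (3S,4S,5R,6S)-1-{[(tert-butyldimethylsilyl)oxy]methyl}-3,6-dihydroxy-4-isopropylcyclohex-1-en-5-yl acetate | O[C@H]1C=C(CO[Si](C)(C)C(C)(C)C)[C@H](O)[C@H](OC(C)=O)[C@H]1C(C)C | intermediate
24 | tigloyl chloride, (E)-2-methylbut-2-enoyl chloride | C/C=C(\C)C(=O)Cl | starting material
25 | (3S,4S,5R,6S)-5-acetoxy-1-{[(tert-butyldimethylsilyl)oxy]methyl}-4-isopropylcyclohex-1-ene-3,6-diyl bis[(E)-2-methylbut-2-enoate] | C/C=C(\C)C(=O)O[C@H]1C=C(CO[Si](C)(C)C(C)(C)C)[C@H](OC(=O)/C(C)=C/C)[C@H](OC(C)=O)[C@H]1C(C)C | intermediate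
26 | (3S,4S,5R,6S)-5-acetoxy-1-(hydroxymethyl)-4-isopropylcyclohex-1-ene-3,6-diyl bis[(E)-2-methylbut-2-enoate] | C/C=C(\C)C(=O)O[C@H]1C=C(CO)[C@H](OC(=O)/C(C)=C/C)[C@H](OC(C)=O)[C@H]1C(C)C | target

Total step count: 15. Longest linear sequence: 14 steps (steps 1, 2, 4–15, from isobutyraldehyde).

Steps most likely to fail

Step 4. The enamine addition to a β-alkyl nitroalkene may be slow or poorly anti-selective, and the carbonate stage may erode C3 by epimerisation of the α-silyloxy aldehyde before ring closure. The fallback sets the two centres in separate catalyst-controlled events; it sets out from 2 and 9 and returns at 13. Iminium-catalysed conjugate addition of 2 to commercial (E)-4-methylpent-2-enal (CC(C)/C=C/C=O) with a diarylprolinol silyl ether should give (R)-4-methyl-3-(nitromethyl)pentanal F1, fixing C4. Catalyst-controlled enamine α-benzoyloxylation with dibenzoyl peroxide should then give (2R,3R)-2-(benzoyloxy)-4-methyl-3-(nitromethyl)pentanal F2, fixing C3. Annulation of F2 with 9 and Cs2CO3 as a separate operation should give ethyl (3S,4R,5S)-3-(benzoyloxy)-4-isopropyl-5-nitrocyclohex-1-ene-1-carboxylate F3. Ethanolysis (K2CO3, EtOH) should give ethyl (3S,4R,5S)-3-hydroxy-4-isopropyl-5-nitrocyclohex-1-ene-1-carboxylate F4, and silylation (TBSCl, imidazole) leads to 13.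

Step 7. The syn elimination may also take the C4 hydrogen, which lies cis to nitrogen, and heating may trigger hydrogen shifts or loss of silanol with aromatisation of the diene. The fallback uses an anti elimination whose geometry excludes C4; it sets out from 15 and returns at 17. Quaternisation with MeI should give ethyl (3S,4R,5S)-3-[(tert-butyldimethylsilyl)oxy]-4-isopropyl-5-(trimethylammonio)cyclohex-1-ene-1-carboxylate iodide F5. Hofmann E2 elimination with KOt-Bu in THF at low temperature can then remove only the anti-periplanar C6 hydrogen, giving 17.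

Step 14. Under the basic acylation the acetyl group may shift from O5 to the neighbouring cis O6 before the hindered C6–OH is esterified, and acylation of C3–OH beside the isopropyl group may stall. The fallback installs the tiglates first and the acetate last; it sets out from 20 and returns at 25.
- O5 is blocked as its PMB ether (NaH, PMBCl, DMF), giving the 5-O-(4-methoxybenzyl) ether of 20 F6.
- HF·pyridine then gives the 5-O-(4-methoxybenzyl) analogue of 22 F7.
- TBSCl and imidazole give the 5-O-(4-methoxybenzyl) analogue of 23 F8.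
- Acylation with 24, pyridine and DMAP gives the 5-O-(4-methoxybenzyl) analogue of 25 F9.
- DDQ in wet CH2Cl2 frees the 5-hydroxy analogue of 25 F10.
- Ac2O and DMAP then give 25.

Further compounds
F1 | step 4 | (R)-4-methyl-3-(nitromethyl)pentanal | O=CC[C@H](C(C)C)C[N+](=O)[O-]
F2 | step 4 | (2R,3R)-2-(benzoyloxy)-4-methyl-3-(nitromethyl)pentanal | O=C[C@H](OC(=O)c1ccccc1)[C@H](C(C)C)C[N+](=O)[O-]
F3 | step 4 | ethyl (3S,4R,5S)-3-(benzoyloxy)-4-isopropyl-5-nitrocyclohex-1-ene-1-carboxylate | CCOC(=O)C1=C[C@H](OC(=O)c2ccccc2)[C@H](C(C)C)[C@@H]([N+](=O)[O-])C1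
F4 | step 4 | ethyl (3S,4R,5S)-3-hydroxy-4-isopropyl-5-nitrocyclohex-1-ene-1-carboxylate | CCOC(=O)C1=C[C@H](O)[C@H](C(C)C)[C@@H]([N+](=O)[O-])C1
F5 | step 7 | ethyl (3S,4R,5S)-3-[(tert-butyldimethylsilyl)oxy]-4-isopropyl-5-(trimethylammonio)cyclohex-1-ene-1-carboxylate iodide | CCOC(=O)C1=C[C@H](O[Si](C)(C)C(C)(C)C)[C@H](C(C)C)[C@@H]([N+](C)(C)C)C1.[I-]
F6 | step 14 | 5-O-(4-methoxybenzyl) ether of 20 | CC(C)(C)[Si](C)(C)O[C@H]1C=C2CO[Si](C(C)(C)C)(C(C)(C)C)O[C@@H]2[C@H](OCc3ccc(OC)cc3)[C@H]1C(C)C
F7 | step 14 | 5-O-(4-methoxybenzyl) analogue of 22 | O[C@H]1C=C(CO)[C@H](O)[C@H](OCc2ccc(OC)cc2)[C@H]1C(C)C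
F8 | step 14 | 5-O-(4-methoxybenzyl) analogue of 23 | O[C@H]1C=C(CO[Si](C)(C)C(C)(C)C)[C@H](O)[C@H](OCc2ccc(OC)cc2)[C@H]1C(C)C
F9 | step 14 | 5-O-(4-methoxybenzyl) analogue of 25 | C/C=C(\C)C(=O)O[C@H]1C=C(CO[Si](C)(C)C(C)(C)C)[C@H](OC(=O)/C(C)=C/C)[C@H](OCc2ccc(OC)cc2)[C@H]1C(C)C
F10 | step 14 | 5-hydroxy analogue of 25 | C/C=C(\C)C(=O)O[C@H]1C=C(CO[Si](C)(C)C(C)(C)C)[C@H](OC(=O)/C(C)=C/C)[C@H](O)[C@H]1C(C)C
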